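**Retrosynthetic overview**

1. The target, (3R)-8-hydroxy-3-[(6S)-6-hydroxyundecyl]-6-methoxy-3,4-dihydroisocoumarin, is unmasked last: one Lewis acid cleaves the C8 methyl ether and the side-chain benzyl ether of a 6,8-dimethoxy O-benzyl precursor.
2. Key disconnection: the lactone ring (ring B) is cut at C4–C4a and C1–C8a. This gives 3,5-dimethoxybenzyne and the four-atom unit C4–C3–O2–C1(=O), which is a β-lactone (oxetan-2-one) closed by one extra acyl–Cα bond. The aryne is inserted into that bond, so ring B is formed last by a four-to-six ring expansion on the finished arene.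
3. Enabling feature: C4 and C1 sit on the neighbouring arene carbons C4a and C8a, and C8a is flanked by the C8 oxygen. A 3-alkoxyaryne takes a carbon nucleophile at the carbon remote from the oxygen (later C4a) and the acyl group at the carbon next to it (later C8a).
4. The β-lactone carries C3 (R) and comes from a catalytic asymmetric ketene–aldehyde cycloaddition on (S)-7-(benzyloxy)dodecanal. An α-silyl group serves as a traceless fluoride trigger. The aldehyde derives from (S)-epichlorohydrin by two Grignard epoxide openings.
5. The aryne precursor comes from 3,5-dimethoxyphenol by carbamate-directed ortho-silylation and triflation.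

Key step: step 10

Assumption: O-trimethylsilylquinidine is taken as the cinchona catalyst that gives the (4R)-lactone from an unbranched aldehyde in step 8; if the sense is the reverse, O-trimethylsilylquinine is used and nothing else changes.

**Route**

Step 1
Reactants: 1 3,5-dimethoxyphenol
Product: 2 3,5-dimethoxyphenyl N-isopropylcarbamate
Conditions: iPrNCO, Et3N (cat.), CH2Cl2, 23 °C
Reagents that add atoms: isopropyl isocyanate CC(C)N=C=O
Why: Amine-catalysed addition of the phenol to the isocyanate (carbamoylation) should give the N–H carbamate, a directing group that can later be removed under mild base.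

Step 2
Reactants: 2 3,5-dimethoxyphenyl N-isopropylcarbamate
Product: 4 3,5-dimethoxy-2-(trimethylsilyl)phenyl N-isopropylcarbamate, via N-silyl carbamate 3 (not isolated)
Conditions: TBSOTf, TMEDA, Et2O, 0 → 23 °C; then n-BuLi, TMEDA, −78 °C; TMSCl, −78 → 23 °C; aq. work-up
Reagents that add atoms: chlorotrimethylsilane C[Si](C)(C)Cl; tert-butyldimethylsilyl triflate CC(C)(C)[Si](C)(C)OS(=O)(=O)C(F)(F)F (its silyl group stays only in 3)
Why: Directed ortho-metalation: after transient N-silylation the carbamate oxygen and the C3 methoxy group together direct lithiation to C2, the position between them (C6 is equivalent by symmetry), the aryllithium is silylated, and aqueous work-up cleaves the N–Si bond.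

Step 3
Reactants: 4 3,5-dimethoxy-2-(trimethylsilyl)phenyl N-isopropylcarbamate
Product: 6 3,5-dimethoxy-2-(trimethylsilyl)phenyl trifluoromethanesulfonate, via 3,5-dimethoxy-2-(trimethylsilyl)phenol 5 (not isolated)
Conditions: DBU, Et2NH, MeCN, 40 °C; then PhNTf2, 23 °C
Reagents that add atoms: N-phenylbis(trifluoromethanesulfonimide) O=S(=O)(N(c1ccccc1)S(=O)(=O)C(F)(F)F)C(F)(F)F
Why: DBU-induced E1cB loss of isopropyl isocyanate (trapped by Et2NH as a urea) frees the phenoxide without touching the aryl–Si bond, and O-triflation then completes the ortho-silylaryl triflate that serves as aryne precursor.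

Step 4
Reactants: 7 (S)-epichlorohydrin; 8 butylmagnesium chloride
Product: 10 (S)-2-pentyloxirane, via (S)-1-chloroheptan-2-ol 9 (not isolated)
Conditions: CuI (5 mol%), THF, −40 → 0 °C; H2O; then NaOH (powder), Et2O, 23 °C
Reagents that add atoms: none
Why: Copper-catalysed Grignard opening of the epoxide at its CH2 terminus (SN2) followed by Williamson ring closure of the chlorohydrin; no bond to the stereocenter is broken, so the (S) carbinol carbon of 9 becomes C2 of (S)-10.

Step 5
Reactants: 10 (S)-2-pentyloxirane; 11 6-bromohex-1-ene
Product: 13 (S)-tridec-1-en-8-ol, via hex-5-enylmagnesium bromide 12 (not isolated)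
Conditions: 11, Mg, THF, 23 °C; then CuI (10 mol%), 10, −30 → 0 °C; H2O
Reagents that add atoms: none
Why: Copper-catalysed SN2 opening of the terminal epoxide at CH2 by the primary Grignard reagent; the stereocenter is not touched and becomes the (S) carbinol carbon, the later C6' of the side chain.

Step 6
Reactants: 13 (S)-tridec-1-en-8-ol
Product: 14 (S)-8-(benzyloxy)tridec-1-ene
Conditions: NaH, BnBr, Bu4NI (cat.), THF/DMF, 0 → 23 °C
Reagents that add atoms: benzyl bromide BrCc1ccccc1
Why: Williamson ether synthesis; the benzyl ether tolerates the amide base, the fluoride and the LiClO4 used later and is cleaved in the last step together with the C8 methyl ether.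

Step 7
Reactants: 14 (S)-8-(benzyloxy)tridec-1-ene
Product: 15 (S)-7-(benzyloxy)dodecanal
Conditions: OsO4 (2 mol%), NaIO4, 2,6-lutidine, dioxane/H2O, 23 °C
Reagents that add atoms: sodium periodate [Na+].[O-]I(=O)(=O)=O (terminal oxidant; the oxygen is passed on by OsO4, O=[Os](=O)(=O)=O)
Why: Lemieux–Johnson oxidation (catalytic dihydroxylation, then periodate cleavage) shortens the terminal alkene by one carbon to the aldehyde, 2,6-lutidine suppressing over-oxidation, and the benzyl ether is inert.

Step 8
Reactants: 15 (S)-7-(benzyloxy)dodecanal; 16 acetyl chloride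
Product: 18 (R)-4-[(S)-6-(benzyloxy)undecyl]oxetan-2-one, via ketene 17 (not isolated)
Conditions: O-trimethylsilylquinidine (10 mol%), LiClO4, iPr2NEt, CH2Cl2/Et2O, −78 °C, slow addition of 16
Reagents that add atoms: none
Why: Alkaloid/LiClO4-catalysed acyl halide–aldehyde cyclocondensation (formal [2+2] of ketene and aldehyde): the ammonium enolate from ketene and the catalyst adds to the lithium-bound aldehyde in a closed transition state and lactonises, the catalyst alone setting C4 as (R) because the ether stereocenter is six bonds away.

Step 9
Reactants: 18 (R)-4-[(S)-6-(benzyloxy)undecyl]oxetan-2-one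
Product: 19 (3R,4R)-4-[(S)-6-(benzyloxy)undecyl]-3-(trimethylsilyl)oxetan-2-one (trans)
Conditions: LiN(iPr)2, TMSCl (in situ quench), THF, −78 °C
Reagents that add atoms: chlorotrimethylsilane C[Si](C)(C)Cl
Why: α-Deprotonation of the β-lactone with in situ silyl trapping: the enolate cannot eliminate because the ring C4–O bond lies in its nodal plane, and C-silylation anti to the C4 chain (O-silylation would give an oxete) should give the trans silyl lactone with C4 untouched.

Step 10
Reactants: 19 (3R,4R)-4-[(S)-6-(benzyloxy)undecyl]-3-(trimethylsilyl)oxetan-2-one; 6 3,5-dimethoxy-2-(trimethylsilyl)phenyl trifluoromethanesulfonate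
Product: 23 (R)-3-[(S)-6-(benzyloxy)undecyl]-6,8-dimethoxyisochroman-1-one, via 3,5-dimethoxybenzyne 20 (not isolated), via lactone enolate 21 (not isolated), via fused cyclobutenoxide 22 (not isolated)
Conditions: TBAT (2.5 equiv), THF, 0 → 23 °C, slow addition of 19; then AcOH, 0 °C
Reagents that add atoms: none
Why: Proposed new method: fluoride from TBAT cleaves both C–Si bonds, giving aryne 20 from 6 by loss of triflate and the ammonium enolate 21 from 19 (the way fluoride-promoted aldol reactions of 3-silyl-oxetan-2-ones begin), and the enolate carbon adds to the aryne. The aryl anion so formed attacks the strained lactone carbonyl to give the fused alkoxide 22, which breaks the former acyl–Cα bond of the lactone in a Grob-type scission that releases both four-membered rings and leaves the six-membered lactone as its C4 carbanion, protonated on quench; if 22 first expels the ring oxygen, the benzocyclobutenone alkoxide formed can re-close to 22 and should end at the same product. The closest known reaction types are the acyl-alkylation of arynes (σ-insertion into the Cα–C(=O) bond of β-ketoesters and malonates under fluoride) and the two-carbon ring expansion of simple ketone enolates with arynes through benzocyclobutenoxides; new here is that the bond cut is the acyl–Cα bond of a lactone that has no second stabilising group. Ring B closes by two-atom ring expansion of the oxetanone (insertion of C4a–C8a into the O=C–CH bond), the transient carbocycle by 4-exo-trig addition. No stereocenter is made: C3 is C4 of the lactone, no bond to it is touched, and the silyl-bearing center of 19 is erased. The step needs regioselectivity, which the methoxy group next to the triple bond secures by distorting the aryne so that the nucleophile bonds to the remote carbon (later C4a) and the anion sits beside oxygen (later C8a), and it needs ring closure to outrun protonation of the aryl anion, for which the aprotic medium and the strained oxetanone carbonyl are relied on.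

Step 11
Reactants: 23 (R)-3-[(S)-6-(benzyloxy)undecyl]-6,8-dimethoxyisochroman-1-one
Product: 24 (R)-8-hydroxy-3-[(S)-6-hydroxyundecyl]-6-methoxyisochroman-1-one (target)
Conditions: BCl3 (4 equiv), CH2Cl2, −78 → 0 °C; then H2O
Reagents that add atoms: none
Why: Chelation-assisted demethylation: BCl3 is held between the C1 carbonyl and the peri C8 methoxy oxygen, so only this methyl ether is cleaved (the C6 ether lacks the assistance), and the same reagent cleaves the secondary benzyl ether at the benzylic C–O bond, leaving both stereocenters untouched.

**Compound list**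

1 | 3,5-dimethoxyphenol | COc1cc(O)cc(OC)c1 | starting material
2 | 3,5-dimethoxyphenyl N-isopropylcarbamate | COc1cc(OC)cc(OC(=O)NC(C)C)c1 | intermediate
3 | 3,5-dimethoxyphenyl N-(tert-butyldimethylsilyl)-N-isopropylcarbamate (formed in the flask) | COc1cc(OC)cc(OC(=O)N(C(C)C)[Si](C)(C)C(C)(C)C)c1 | intermediate
4 | 3,5-dimethoxy-2-(trimethylsilyl)phenyl N-isopropylcarbamate | COc1cc(OC)c([Si](C)(C)C)c(OC(=O)NC(C)C)c1 | intermediate
5 | 3,5-dimethoxy-2-(trimethylsilyl)phenol (formed in the flask) | COc1cc(OC)c([Si](C)(C)C)c(O)c1 | intermediate
6 | 3,5-dimethoxy-2-(trimethylsilyl)phenyl trifluoromethanesulfonate | COc1cc(OC)c([Si](C)(C)C)c(OS(=O)(=O)C(F)(F)F)c1 | intermediate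
7 | (S)-epichlorohydrin | ClC[C@@H]1CO1 | starting material
8 | butylmagnesium chloride | CCCC[Mg]Cl | starting material
9 | (S)-1-chloroheptan-2-ol (formed in the flask) | CCCCC[C@H](O)CCl | intermediate
10 | (S)-2-pentyloxirane | CCCCC[C@H]1CO1 | intermediate
11 | 6-bromohex-1-ene | C=CCCCCBr | starting material
12 | hex-5-enylmagnesium bromide (formed in the flask) | C=CCCCC[Mg]Br | intermediate
13 | (S)-tridec-1-en-8-ol | C=CCCCCC[C@@H](O)CCCCC | intermediate
14 | (S)-8-(benzyloxy)tridec-1-ene | C=CCCCCC[C@@H](OCc1ccccc1)CCCCC | intermediate
15 | (S)-7-(benzyloxy)dodecanal | O=CCCCCC[C@@H](OCc1ccccc1)CCCCC | intermediate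
16 | acetyl chloride | CC(=O)Cl | starting material
17 | ketene (formed in the flask) | C=C=O | intermediate
18 | (R)-4-[(S)-6-(benzyloxy)undecyl]oxetan-2-one | O=C1C[C@@H](CCCCC[C@@H](OCc2ccccc2)CCCCC)O1 | intermediate
19 | (3R,4R)-4-[(S)-6-(benzyloxy)undecyl]-3-(trimethylsilyl)oxetan-2-one (trans) | O=C1[C@H]([Si](C)(C)C)[C@@H](CCCCC[C@@H](OCc2ccccc2)CCCCC)O1 | intermediate
20 | 3,5-dimethoxybenzyne (1,2-didehydro-3,5-dimethoxybenzene; formed in the flask) | COC1=CC(OC)=CC#C1 | intermediate
21 | tetrabutylammonium enolate of lactone 18, (R) at C4 (formed in the flask) | [O-]C1=C[C@@H](CCCCC[C@@H](OCc2ccccc2)CCCCC)O1.CCCC[N+](CCCC)(CCCC)CCCC | intermediate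
22 | tetrabutylammonium salt of the tetrahedral adduct: dimethoxybenzocyclobutenoxide whose carbinolate carbon and neighbouring sp3 carbon are bridged by O–CH(side chain) as a cis-fused oxetane, aryl–C bond anti to the side chain (formed in the flask) | COc1cc(OC)c3c(c1)[C@@H]1[C@@H](CCCCC[C@@H](OCc2ccccc2)CCCCC)O[C@@]13[O-].CCCC[N+](CCCC)(CCCC)CCCC | intermediate
23 | (R)-3-[(S)-6-(benzyloxy)undecyl]-6,8-dimethoxyisochroman-1-one | COc1cc2C[C@@H](CCCCC[C@@H](OCc3ccccc3)CCCCC)OC(=O)c2c(OC)c1 | intermediate
24 | (R)-8-hydroxy-3-[(S)-6-hydroxyundecyl]-6-methoxyisochroman-1-one | COc1cc2C[C@@H](CCCCC[C@@H](O)CCCCC)OC(=O)c2c(O)c1 | target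

**Step count and risks**

Total step count: 11. Longest linear sequence: 8 (steps 4 to 11).

Steps most likely to fail:

1. Step 10 (Proposed new method). Three processes may divert it: decay or self-acylation of the lactone enolate before it meets the aryne; protonation of the aryl anion before it closes onto the lactone carbonyl, which stops at simple α-arylation; and β-elimination of the C4 carbanion (ring opening of the new lactone) before it is protonated. The fallback uses known chemistry, sets out from aldehyde 15 and silyl triflate 6, and comes back at 23. Seyferth–Gilbert homologation of 15 with the Ohira–Bestmann reagent (K2CO3, MeOH) should give (S)-8-(benzyloxy)tridec-1-yne F1. A copper-catalysed three-component coupling of F1, CO2 and the aryne released from 6 [CsF, (IPr)CuCl (cat.), Cs2CO3, MeCN] then forms the same two aryl bonds: the alkynylcopper adds to the aryne carbon remote from the methoxy group, the arylcopper next to oxygen takes up CO2, and the carboxylate closes 6-endo onto the alkyne to give 3-[(S)-6-(benzyloxy)undecyl]-6,8-dimethoxy-1H-isochromen-1-one F2. Enantioselective hydrogenation of the C3=C4 bond of F2 [H2, Ru(2-methylallyl)2(cod), chiral N-heterocyclic carbene ligand in the enantiomeric form that gives 3R, KOtBu] should then deliver 23, with C3 set by the catalyst.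

2. Step 9. The lithium enolate of a 3-unsubstituted β-lactone may acylate itself or open before it is silylated. The fallback sets out from aldehyde 15 and comes back at 23. A [2+2] cycloaddition of (trimethylsilyl)ketene with 15 under a chiral aluminium Lewis acid [methylaluminium N,N'-bis(trifluoromethanesulfonyl)-1,2-diphenylethylenediamide, enantiomer chosen for 4R] builds the silyl lactone directly as (4R)-4-[(S)-6-(benzyloxy)undecyl]-3-(trimethylsilyl)oxetan-2-one F3, a mixture of C3 epimers. The C3 configuration is erased in step 10, so F3 is used there in place of 19. The enolate is then never made with an amide base, and steps 8 and 9 are both bypassed.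

3. Step 8. Facial selectivity may be insufficient with this long-chain aldehyde, and the amine base may cause aldol self-condensation of the enolisable aldehyde. The fallback sets out from 15 and comes back at 18. Roskamp homologation of 15 (ethyl diazoacetate, SnCl2 cat., CH2Cl2) should give ethyl (S)-9-(benzyloxy)-3-oxotetradecanoate F4. Noyori hydrogenation (H2, RuCl2[(R)-BINAP], EtOH) sets the carbinol center in ethyl (3R,9S)-9-(benzyloxy)-3-hydroxytetradecanoate F5 with a known sense of induction. Saponification (LiOH, THF/H2O) gives (3R,9S)-9-(benzyloxy)-3-hydroxytetradecanoic acid F6. Lactonisation through carboxyl activation (PhSO2Cl, pyridine, 0 °C) leaves the C–O bond of the carbinol intact and should return 18 with retention.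

Further compounds
F1 | step 10 | (S)-8-(benzyloxy)tridec-1-yne | C#CCCCCC[C@@H](OCc1ccccc1)CCCCC
F2 | step 10 | 3-[(S)-6-(benzyloxy)undecyl]-6,8-dimethoxy-1H-isochromen-1-one | COc1cc2C=C(CCCCC[C@@H](OCc3ccccc3)CCCCC)OC(=O)c2c(OC)c1
F3 | step 9 | (4R)-4-[(S)-6-(benzyloxy)undecyl]-3-(trimethylsilyl)oxetan-2-one, mixture of C3 epimers | O=C1C([Si](C)(C)C)[C@@H](CCCCC[C@@H](OCc2ccccc2)CCCCC)O1
F4 | step 8 | ethyl (S)-9-(benzyloxy)-3-oxotetradecanoate | CCOC(=O)CC(=O)CCCCC[C@@H](OCc1ccccc1)CCCCC
F5 | step 8 | ethyl (3R,9S)-9-(benzyloxy)-3-hydroxytetradecanoate | CCOC(=O)C[C@H](O)CCCCC[C@@H](OCc1ccccc1)CCCCC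
F6 | step 8 | (3R,9S)-9-(benzyloxy)-3-hydroxytetradecanoic acid | OC(=O)C[C@H](O)CCCCC[C@@H](OCc1ccccc1)CCCCC
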